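Everything hinges on disconnecting ring B at C9–C10. Two fragments are prepared: ring A with the C5 tertiary alcohol beside an exocyclic methylene on C10, and ring C as a cyclopentene that already holds C13 and C14. They are linked through C6–C7, and C7 is raised to a ketone conjugated with C8=C9. An iron hydride then adds a hydrogen atom to the methylene; the C10 radical so formed bonds to C9, which closes ring B and creates C10, C9 and C8 at once. The step draws on two features of ring B: the C10 methyl can be written as a methylene plus one hydrogen atom, and C9 lies β to the C7 oxygen.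

Key step: step 23

Numbering: the atom numbers of the target are used for every fragment. Ring A = C1–C5 and C10 (C1 oxygen, C4 gem-dimethyl, C5 hydroxyl, C10 methyl); ring B = C5–C10 (C7 oxygen); ring C = C8, C9, C11, C13, C14; C12 = lactone carbonyl on C13; C15, C16 = two-carbon arm on C13; C17 = one-carbon arm on C14. α and β mean below and above the target drawn with the C10 methyl up.

Assumption: 2-(2,6,6-trimethylcyclohex-1-en-1-yl)acetaldehyde (β-homocyclocitral) and methyl 3-oxocyclopent-1-ene-1-carboxylate are taken as bought.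

Remark on the chemistry: an undirected oxidant should reach the final enol lactone from the face away from the C14 substituent, which is the wrong face. The epoxide oxygen is therefore delivered from the C17 hydroxyl before C17 is oxidised, and the protecting groups (4-methoxybenzyl on O1, tert-butyldiphenylsilyl on O17) are chosen to allow this order.

Step 1
Reactants: 1 β-homocyclocitral, 2-(2,6,6-trimethylcyclohex-1-en-1-yl)acetaldehyde
Product: 2 2-(2,6,6-trimethylcyclohex-1-en-1-yl)ethanol
Conditions: NaBH4, MeOH, 0 °C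
Reagents that add atoms: none
Why: Borohydride reduction of the aldehyde; the tetrasubstituted alkene is untouched and no stereocentre arises.

Step 2
Reactants: 2 2-(2,6,6-trimethylcyclohex-1-en-1-yl)ethanol
Product: 3 tert-butyldimethyl[2-(2,6,6-trimethylcyclohex-1-en-1-yl)ethoxy]silane
Conditions: t-BuMe2SiCl, imidazole, CH2Cl2, rt
Reagents that add atoms: tert-butyldimethylsilyl chloride, CC(C)(C)[Si](C)(C)Cl
Why: Silyl ether formation on a primary alcohol, so that the C7 oxygen survives oxidation, hydride and amide base.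

Step 3
Reactants: 3 silyl ether of the homologated alcohol
Product: 4 3-[2-(tert-butyldimethylsilyloxy)ethyl]-2,4,4-trimethylcyclohex-2-en-1-one (C1 ketone)
Conditions: CrO3, 3,5-dimethylpyrazole, CH2Cl2, −20 °C
Reagents that add atoms: chromium trioxide, O=[Cr](=O)=O
Why: Chromium-mediated allylic oxidation should strike the ring methylene next to the methyl-bearing alkene carbon (C1), the usual site in 2,6,6-trimethylcyclohexenes, and give the conjugated enone; the side-chain allylic CH2 should react more slowly.

Step 4
Reactants: 4 ring A enone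
Product: 5 (S)-3-[2-(tert-butyldimethylsilyloxy)ethyl]-2,4,4-trimethylcyclohex-2-en-1-ol (1α-OH)
Conditions: (R)-Me-CBS oxazaborolidine (0.2 equiv), BH3·SMe2, THF, −20 °C
Reagents that add atoms: none
Why: Corey–Bakshi–Shibata reduction in which the fully substituted alkene arm acts as the large group should deliver hydride to one face of the ketone and set C1 as the (S) alcohol.

Step 5
Reactants: 5 (S)-allylic alcohol
Product: 6 1-[2-(tert-butyldimethylsilyloxy)ethyl]-2,2,6-trimethyl-7-oxabicyclo[4.1.0]heptan-5-ol with the epoxide oxygen cis to the hydroxyl (5α,10α-epoxide; 1α-OH)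
Conditions: VO(acac)2 (2 mol %), t-BuOOH, PhMe, 0 °C → rt
Reagents that add atoms: tert-butyl hydroperoxide, CC(C)(C)OO
Why: Vanadium-catalysed hydroxyl-directed epoxidation delivers oxygen to the tetrasubstituted alkene from the face of the C1 hydroxyl, which sets the C5–O bond α.

Step 6
Reactants: 6 cis-epoxy alcohol
Product: 7 4-methoxybenzyl ether of 6 (1α-OPMB; 5α,10α-epoxide)
Conditions: NaH, 4-MeOC6H4CH2Cl, Bu4NI (cat.), THF/DMF, 0 °C → rt
Reagents that add atoms: 4-methoxybenzyl chloride, COc1ccc(CCl)cc1
Why: Williamson etherification of the secondary alkoxide; the alkoxide is cis to the epoxide oxygen and so cannot open it.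

Step 7
Reactants: 7 epoxide 4-methoxybenzyl ether
Product: 8 1-[2-(tert-butyldimethylsilyloxy)ethyl]-3-(4-methoxybenzyloxy)-6,6-dimethyl-2-methylenecyclohexan-1-ol (5α-OH cis to 1α-OPMB; C10=CH2)
Conditions: LiNEt2 (Et2NH, n-BuLi), Et2O/hexane, 0 °C → reflux
Reagents that add atoms: none
Why: Base-induced epoxide-to-allylic-alcohol isomerisation (syn β-elimination): the amide should take a proton from the C10 methyl, the least substituted β-position (the C1 hydrogen is anti to the epoxide oxygen), which breaks C10–O and leaves the C5–O bond and its configuration intact.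

Step 8
Reactants: 8 ring A methylene carbinol silyl ether
Product: 9 1-(2-hydroxyethyl)-3-(4-methoxybenzyloxy)-6,6-dimethyl-2-methylenecyclohexan-1-ol
Conditions: Bu4NF, THF, rt
Reagents that add atoms: none
Why: Fluoride cleavage of the only silyl ether.

Step 9
Reactants: 9 ring A diol
Product: 10 2-[1-hydroxy-3-(4-methoxybenzyloxy)-6,6-dimethyl-2-methylenecyclohexyl]acetaldehyde (C7 aldehyde; 5α-OH; 1α-OPMB)
Conditions: TEMPO (cat.), PhI(OAc)2, CH2Cl2, rt
Reagents that add atoms: none
Why: Nitroxyl-catalysed oxidation of the primary alcohol stops at the aldehyde in dichloromethane, cannot touch the tertiary alcohol and is mild enough for a β-hydroxy aldehyde.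

Step 10
Reactants: 11 methyl 3-oxocyclopent-1-ene-1-carboxylate
Product: 12 methyl (S)-3-hydroxycyclopent-1-ene-1-carboxylate (C8 β-OH)
Conditions: (R)-Me-CBS oxazaborolidine (0.2 equiv), BH3·SMe2, THF, −30 °C
Reagents that add atoms: none
Why: Corey–Bakshi–Shibata reduction of the ring ketone with the alkene arm as the large group should give the (S) allylic alcohol, the C8 centre that relays all later ring C stereochemistry.

Step 11
Reactants: 12 (S)-hydroxy ester
Product: 13 methyl (S)-3-{[(bromomethyl)dimethylsilyl]oxy}cyclopent-1-ene-1-carboxylate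
Conditions: BrCH2SiMe2Cl, Et3N, DMAP (cat.), CH2Cl2, 0 °C
Reagents that add atoms: (bromomethyl)chlorodimethylsilane, C[Si](C)(Cl)CBr
Why: Silylation of the allylic alcohol installs a tethered hydroxymethyl radical equivalent.

Step 12
Reactants: 13 bromomethylsilyl ether
Product: 16 cis-fused hydroxy lactone 6-hydroxy-3-oxabicyclo[3.3.0]octan-2-one (C8 β-OH on the same face as the lactone CH2), via bicyclic siloxane 14 (not isolated), via diol ester 15 (not isolated)
Conditions: Bu3SnH, AIBN (cat.), PhH, 80 °C; then KF, KHCO3, 30% H2O2, THF/MeOH, rt; then DBU (cat.), PhMe, 60 °C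
Reagents that add atoms: hydrogen peroxide, OO
Why: Tin hydride radical cyclisation of the α-silyl radical, 5-exo-trig onto the β-carbon of the unsaturated ester (C14), can only give the cis-fused oxasilolane and so sets C14 with C17 syn to the C8 oxygen; Tamao oxidation frees the diol and the C17 hydroxyl closes the γ-lactone, C13 epimerising under the amidine until the only possible cis-fused lactone has formed.

Step 13
Reactants: 16 hydroxy lactone
Product: 17 6-(2-methoxypropan-2-yloxy)-3-oxabicyclo[3.3.0]octan-2-one (mixed acetal on O8)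
Conditions: 2-methoxypropene, PPTS (cat.), CH2Cl2, 0 °C
Reagents that add atoms: 2-methoxypropene, COC(C)=C
Why: Acid-catalysed addition of the alcohol to the enol ether gives a mixed acetal that resists base and hydride, adds no stereocentre and, unlike a silyl group, cannot migrate to the C17 alkoxide formed in step 16.

Step 14
Reactants: 17 protected lactone
Product: 18 tert-butyl 6-(2-methoxypropan-2-yloxy)-2-oxo-3-oxabicyclo[3.3.0]octane-1-carboxylate (C12 ester α on C13; lactone carbonyl β)
Conditions: LiN(iPr)2, THF, −78 °C; then (t-BuOCO)2O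
Reagents that add atoms: di-tert-butyl dicarbonate, CC(C)(C)OC(=O)OC(=O)OC(C)(C)C
Why: Claisen-type C-acylation of the lactone enolate; because the two five-membered rings can only be cis-fused, the new ester must end up anti to the C17 carbon, which sets the quaternary C13.

Step 15
Reactants: 18 lactone tert-butyl ester
Product: 19 tert-butyl 2-hydroxy-6-(2-methoxypropan-2-yloxy)-3-oxabicyclo[3.3.0]octane-1-carboxylate (lactol; both anomers)
Conditions: i-Bu2AlH (1.1 equiv), CH2Cl2, −78 °C
Reagents that add atoms: none
Why: Partial reduction of the lactone to the lactol at low temperature; the hindered tert-butyl ester is left.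

Step 16
Reactants: 19 lactol
Product: 20 tert-butyl 2-(hydroxymethyl)-1-(2-methoxyethenyl)-3-(2-methoxypropan-2-yloxy)cyclopentane-1-carboxylate (enol ether arm, C17 arm and O8 all β; ester α)
Conditions: Ph3P(CH2OMe)Cl, KN(SiMe3)2, THF, 0 °C → rt
Reagents that add atoms: (methoxymethyl)triphenylphosphonium chloride, COC[P+](c1ccccc1)(c1ccccc1)c1ccccc1.[Cl-]
Why: Wittig methoxymethylenation of the open hydroxy-aldehyde form of the lactol adds C16 at the aldehyde oxidation level and frees the C17 alcohol; the aldehyde has no α-hydrogen, so nothing can epimerise.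

Step 17
Reactants: 20 enol ether alcohol
Product: 21 tert-butyldiphenylsilyl ether of 20 at O17
Conditions: t-BuPh2SiCl, Et3N, DMAP (cat.), CH2Cl2, rt
Reagents that add atoms: tert-butyldiphenylsilyl chloride, CC(C)(C)[Si](Cl)(c1ccccc1)c1ccccc1
Why: Silylation of the primary alcohol with an acid-stable silyl group.

Step 18
Reactants: 21 silylated enol ether
Product: 22 tert-butyl 1-(2,2-dimethoxyethyl)-3-hydroxy-2-[(tert-butyldiphenylsilyloxy)methyl]cyclopentane-1-carboxylate (C8 β-OH)
Conditions: PPTS (cat.), MeOH, rt
Reagents that add atoms: methanol, CO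
Why: Acid-catalysed addition of methanol to the enol ether gives the dimethyl acetal, and the same conditions methanolyse the mixed acetal on the C8 oxygen.

Step 19
Reactants: 22 ring C alcohol
Product: 23 tert-butyl 1-(2,2-dimethoxyethyl)-3-oxo-2-[(tert-butyldiphenylsilyloxy)methyl]cyclopentane-1-carboxylate (C8 ketone)
Conditions: Dess–Martin periodinane, NaHCO3, CH2Cl2, rt
Reagents that add atoms: none
Why: Dess–Martin oxidation of the secondary alcohol under buffered non-basic conditions, so that the β-silyloxy ketone does not eliminate.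

Step 20
Reactants: 23 ring C ketone
Product: 24 tert-butyl 1-(2,2-dimethoxyethyl)-5-[(tert-butyldiphenylsilyloxy)methyl]-4-(trifluoromethylsulfonyloxy)cyclopent-3-ene-1-carboxylate (C8 enol triflate; C17 and C15 arms β; ester α)
Conditions: KN(SiMe3)2, THF, −78 °C; then PhNTf2
Reagents that add atoms: N-phenylbis(trifluoromethanesulfonimide), O=S(=O)(N(c1ccccc1)S(=O)(=O)C(F)(F)F)C(F)(F)F
Why: Kinetic deprotonation at the unhindered C9 methylene and O-sulfonylation of the enolate give the enol triflate with the double bond at C8=C9; the C14 hydrogen is not touched.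

Step 21
Reactants: 10 ring A aldehyde; 24 ring C enol triflate
Product: 25 coupled C7 carbinol (both C7 epimers; ring A methylene carbinol joined through C6–C7 to the cyclopentene)
Conditions: CrCl2 (4 equiv), NiCl2 (2 mol %), DMF, rt
Reagents that add atoms: none
Why: Nozaki–Hiyama–Kishi coupling (nickel activates the enol triflate, the vinyl group passes to chromium and adds to the aldehyde) tolerates the free tertiary alcohol, ester, acetal and ethers; the C7 epimer mixture is immaterial because step 22 oxidises it.

Step 22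
Reactants: 25 coupled carbinol
Product: 26 ring A methylene carbinol linked to the ring C cyclopentenyl ketone (1α-OPMB; 5α-OH; C10=CH2; C7 ketone; C8=C9; C13 and C14 as in 24)
Conditions: Dess–Martin periodinane, NaHCO3, CH2Cl2, 0 °C
Reagents that add atoms: none
Why: Dess–Martin oxidation of the secondary allylic alcohol gives the enone; the tertiary alcohol cannot react.

Step 23
Reactants: 26 methylene carbinol enone
Product: 27 tricyclic C7 ketone (10β-methyl; 5α-OH; 9α-H; 8β-H; 1α-OPMB; C17 arm β as its silyl ether; C13 with acetal arm β and tert-butyl ester α)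
Conditions: Fe(acac)3 (0.5 equiv), PhSiH3 (2.5 equiv), EtOH/(CH2OH)2 5:1, 60 °C
Reagents that add atoms: none
Why: Metal-hydride hydrogen atom transfer followed by radical conjugate addition (Giese addition): the iron hydride formed from Fe(acac)3, PhSiH3 and ethanol gives a hydrogen atom to the CH2 end of the 1,1-disubstituted C10 alkene, the tertiary C10 radical adds to C9, the β-carbon of the cyclopentenyl ketone, and the C8 α-keto radical is reduced to the enolate and protonated by ethanol, so that iron turns over. The closest known reaction type is the iron-mediated reductive coupling of unactivated olefins with enones, which is used intramolecularly to close decalins that carry a quaternary carbon next to a tertiary alcohol. Ring B closes 6-endo-trig, because the nucleophilic tertiary radical seeks the electrophilic β-carbon, whereas 5-exo attack at C8 would be polarity-mismatched and leave an unstabilised radical. C10 and C9 are set in a chair-like transition state with the C6 arm equatorial on ring A and the cyclopentene attached equatorially, which gives the 10β-methyl trans-decalin with 9α-H; C8 lies α to the ketone and should settle as the trans-fused 8β-H epimer on protonation or enolisation. The step needs hydrogen transfer to the methylene and not to the enone, which the electron-rich unhindered 1,1-disubstituted alkene secures, and attack on the β-face of ring C, which the C13 ester on the α-face favours but the C14 arm opposes.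

Step 24
Reactants: 27 tricyclic ketone
Product: 28 7β-alcohol of 27
Conditions: NaBH4, MeOH, −20 → 0 °C
Reagents that add atoms: none
Why: Borohydride reduction by axial attack on the α-face of ring B, the face of the C5 hydroxyl and away from the C14 arm, should give the equatorial 7β-alcohol and so set C7.

Step 25
Reactants: 28 7β-alcohol
Product: 29 1α,5α,7β-triol (O1 freed; other groups as in 28)
Conditions: DDQ, CH2Cl2/pH 7 buffer 10:1, 0 °C
Reagents that add atoms: none
Why: Oxidative cleavage of the 4-methoxybenzyl ether by the quinone in wet solvent (hydride abstraction, then hydrolysis of the oxocarbenium ion); silyl ether, acetal and ester are inert.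

Step 26
Reactants: 29 triol
Product: 30 1α,7β-diacetate with free 5α-OH
Conditions: Ac2O, pyridine, DMAP (cat.), CH2Cl2, rt
Reagents that add atoms: acetic anhydride, CC(=O)OC(C)=O
Why: Acylation of the two secondary alcohols under nucleophilic catalysis; the tertiary C5 hydroxyl is too hindered to react at room temperature.

Step 27
Reactants: 30 diacetate
Product: 32 spiro enol lactone (C12 lactone closed on O–C16 with C15=C16; C17 silyl ether kept), via hydroxy lactone 31 (not isolated)
Conditions: CF3CO2H/CH2Cl2/H2O 20:78:2, 0 °C → rt, evaporate; then MsCl, Et3N, CH2Cl2, −20 → 0 °C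
Reagents that add atoms: none
Why: Acidolysis of the tert-butyl ester and hydrolysis of the acetal give the γ-aldehydo acid, which closes to the five-membered hydroxy lactone (pseudo-acid); sulfonylation of its hemiacetal hydroxyl and amine-induced elimination, the pseudo-acid chloride route to enol lactones, give the 2(3H)-furanone, whose double bond can only be C15=C16 because C13 is quaternary.

Step 28
Reactants: 32 enol lactone silyl ether
Product: 33 enol lactone with free C17 hydroxymethyl
Conditions: HF·pyridine, pyridine, THF, 0 °C → rt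
Reagents that add atoms: none
Why: Fluoride cleavage of the silyl ether under buffered weakly acidic conditions that spare the acetates and the enol lactone, which a basic fluoride source would open.

Step 29
Reactants: 33 enol lactone alcohol
Product: 34 15,16-epoxy lactone with free C17 hydroxymethyl (epoxide oxygen on the lactone face that looks at C14)
Conditions: VO(acac)2 (5 mol %), t-BuOOH (decane), CH2Cl2, 0 °C
Reagents that add atoms: tert-butyl hydroperoxide, CC(C)(C)OO
Why: Vanadium-catalysed hydroxyl-directed epoxidation: the C17 alkoxide on vanadium, cis to C15 on ring C, hands the peroxide oxygen to the enol double bond on the face that looks at C14, the face an undirected oxidant would avoid because the C14 arm covers it, which sets C15 and C16.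

Step 30
Reactants: 34 epoxy lactone alcohol
Product: 35 C17 carboxylic acid of the epoxy lactone
Conditions: TEMPO (cat.), PhI(OAc)2 (2.2 equiv), MeCN/pH 7 buffer, 0 °C → rt
Reagents that add atoms: water, O
Why: Nitroxyl-catalysed oxidation of the primary alcohol through the aldehyde hydrate to the carboxylic acid; the only other free alcohol is tertiary, the neutral buffer spares the acyloxy epoxide, and C14 already has the more stable configuration with C17 trans to C7.

Step 31
Reactants: 35 epoxy lactone acid
Product: 36 spirocaesalmin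
Conditions: Me3SiCHN2, PhMe/MeOH 4:1, 0 °C
Reagents that add atoms: (trimethylsilyl)diazomethane, C[Si](C)(C)C=[N+]=[N-]
Why: Esterification of the carboxylic acid with a diazoalkane under neutral conditions gives the methyl ester and completes the target.

Compound list
1 | β-homocyclocitral, 2-(2,6,6-trimethylcyclohex-1-en-1-yl)acetaldehyde | CC1=C(CC=O)C(C)(C)CCC1 | starting material
2 | 2-(2,6,6-trimethylcyclohex-1-en-1-yl)ethanol | CC1=C(CCO)C(C)(C)CCC1 | intermediate
3 | tert-butyldimethyl[2-(2,6,6-trimethylcyclohex-1-en-1-yl)ethoxy]silane | CC1=C(CCO[Si](C)(C)C(C)(C)C)C(C)(C)CCC1 | intermediate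
4 | 3-[2-(tert-butyldimethylsilyloxy)ethyl]-2,4,4-trimethylcyclohex-2-en-1-one | CC1=C(CCO[Si](C)(C)C(C)(C)C)C(C)(C)CCC1=O | intermediate
5 | (S)-3-[2-(tert-butyldimethylsilyloxy)ethyl]-2,4,4-trimethylcyclohex-2-en-1-ol | CC1=C(CCO[Si](C)(C)C(C)(C)C)C(C)(C)CC[C@@H]1O | intermediate
6 | cis-epoxy alcohol (5α,10α-epoxide, 1α-OH) | C[C@@]12O[C@]1(CCO[Si](C)(C)C(C)(C)C)C(C)(C)CC[C@@H]2O | intermediate
7 | 4-methoxybenzyl ether of 6 | C[C@@]12O[C@]1(CCO[Si](C)(C)C(C)(C)C)C(C)(C)CC[C@@H]2OCc1ccc(OC)cc1 | intermediate
8 | ring A methylene carbinol, C7 silyl ether (5α-OH, 1α-OPMB, C10=CH2) | C=C1[C@@H](OCc2ccc(OC)cc2)CCC(C)(C)[C@]1(O)CCO[Si](C)(C)C(C)(C)C | intermediate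
9 | ring A methylene carbinol, C7 alcohol | C=C1[C@@H](OCc2ccc(OC)cc2)CCC(C)(C)[C@]1(O)CCO | intermediate
10 | ring A methylene carbinol, C7 aldehyde | C=C1[C@@H](OCc2ccc(OC)cc2)CCC(C)(C)[C@]1(O)CC=O | intermediate
11 | methyl 3-oxocyclopent-1-ene-1-carboxylate | COC(=O)C1=CC(=O)CC1 | starting material
12 | methyl (S)-3-hydroxycyclopent-1-ene-1-carboxylate | COC(=O)C1=C[C@@H](O)CC1 | intermediate
13 | methyl (S)-3-{[(bromomethyl)dimethylsilyl]oxy}cyclopent-1-ene-1-carboxylate | COC(=O)C1=C[C@@H](O[Si](C)(C)CBr)CC1 | intermediate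
14 | cis-fused oxasilolane ester (C8–O–SiMe2–C17 ring; ester β) | COC(=O)[C@@H]1CC[C@@H]2O[Si](C)(C)C[C@H]12 | intermediate (not isolated)
15 | methyl 3-hydroxy-2-(hydroxymethyl)cyclopentane-1-carboxylate, all-cis | COC(=O)[C@@H]1CC[C@H](O)[C@@H]1CO | intermediate (not isolated)
16 | 6-hydroxy-3-oxabicyclo[3.3.0]octan-2-one, cis-fused, OH syn to the lactone CH2 | O=C1OC[C@H]2[C@@H](O)CC[C@@H]12 | intermediate
17 | 6-(2-methoxypropan-2-yloxy)-3-oxabicyclo[3.3.0]octan-2-one | O=C1OC[C@H]2[C@@H](OC(C)(C)OC)CC[C@@H]12 | intermediate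
18 | tert-butyl 6-(2-methoxypropan-2-yloxy)-2-oxo-3-oxabicyclo[3.3.0]octane-1-carboxylate | O=C1OC[C@H]2[C@@H](OC(C)(C)OC)CC[C@@]12C(=O)OC(C)(C)C | intermediate
19 | corresponding lactol (anomers) | OC1OC[C@H]2[C@@H](OC(C)(C)OC)CC[C@@]12C(=O)OC(C)(C)C | intermediate
20 | tert-butyl 2-(hydroxymethyl)-1-(2-methoxyethenyl)-3-(2-methoxypropan-2-yloxy)cyclopentane-1-carboxylate (E/Z) | COC=C[C@]1(C(=O)OC(C)(C)C)CC[C@H](OC(C)(C)OC)[C@@H]1CO | intermediate
21 | O17 tert-butyldiphenylsilyl ether of 20 | COC=C[C@]1(C(=O)OC(C)(C)C)CC[C@H](OC(C)(C)OC)[C@@H]1CO[Si](c2ccccc2)(c2ccccc2)C(C)(C)C | intermediate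
22 | tert-butyl 1-(2,2-dimethoxyethyl)-3-hydroxy-2-[(tert-butyldiphenylsilyloxy)methyl]cyclopentane-1-carboxylate | COC(OC)C[C@]1(C(=O)OC(C)(C)C)CC[C@H](O)[C@@H]1CO[Si](c2ccccc2)(c2ccccc2)C(C)(C)C | intermediate
23 | corresponding C8 ketone | COC(OC)C[C@]1(C(=O)OC(C)(C)C)CCC(=O)[C@@H]1CO[Si](c2ccccc2)(c2ccccc2)C(C)(C)C | intermediate
24 | ring C enol triflate | COC(OC)C[C@]1(C(=O)OC(C)(C)C)CC=C(OS(=O)(=O)C(F)(F)F)[C@@H]1CO[Si](c2ccccc2)(c2ccccc2)C(C)(C)C | intermediate
25 | coupled C7 carbinol (C7 epimers) | C=C1[C@@H](OCc2ccc(OC)cc2)CCC(C)(C)[C@]1(O)CC(O)C1=CC[C@](CC(OC)OC)(C(=O)OC(C)(C)C)[C@H]1CO[Si](c1ccccc1)(c1ccccc1)C(C)(C)C | intermediate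
26 | ring A methylene carbinol linked to ring C cyclopentenyl ketone | C=C1[C@@H](OCc2ccc(OC)cc2)CCC(C)(C)[C@]1(O)CC(=O)C1=CC[C@](CC(OC)OC)(C(=O)OC(C)(C)C)[C@H]1CO[Si](c1ccccc1)(c1ccccc1)C(C)(C)C | intermediate
27 | tricyclic C7 ketone with C10 methyl and C5 hydroxyl | CC(C)(C)[Si](c1ccccc1)(c1ccccc1)OC[C@H]1[C@@H]2C(=O)C[C@@]3(O)C(C)(C)CC[C@H](OCc4ccc(OC)cc4)[C@]3(C)[C@H]2C[C@]1(CC(OC)OC)C(=O)OC(C)(C)C | intermediate
28 | 7β-alcohol | CC(C)(C)[Si](c1ccccc1)(c1ccccc1)OC[C@H]1[C@@H]2[C@@H](O)C[C@@]3(O)C(C)(C)CC[C@H](OCc4ccc(OC)cc4)[C@]3(C)[C@H]2C[C@]1(CC(OC)OC)C(=O)OC(C)(C)C | intermediate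
29 | 1α,5α,7β-triol | CC(C)(C)[Si](c1ccccc1)(c1ccccc1)OC[C@H]1[C@@H]2[C@@H](O)C[C@@]3(O)C(C)(C)CC[C@H](O)[C@]3(C)[C@H]2C[C@]1(CC(OC)OC)C(=O)OC(C)(C)C | intermediate
30 | 1α,7β-diacetate | CC(C)(C)[Si](c1ccccc1)(c1ccccc1)OC[C@H]1[C@@H]2[C@@H](OC(C)=O)C[C@@]3(O)C(C)(C)CC[C@H](OC(C)=O)[C@]3(C)[C@H]2C[C@]1(CC(OC)OC)C(=O)OC(C)(C)C | intermediate
31 | spiro hydroxy lactone (pseudo-acid; C16 epimers) | CC(C)(C)[Si](c1ccccc1)(c1ccccc1)OC[C@H]1[C@@H]2[C@@H](OC(C)=O)C[C@@]3(O)C(C)(C)CC[C@H](OC(C)=O)[C@]3(C)[C@H]2C[C@]12C(=O)OC(O)C2 | intermediate (not isolated)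
32 | spiro enol lactone, O17 silyl ether | CC(C)(C)[Si](c1ccccc1)(c1ccccc1)OC[C@H]1[C@@H]2[C@@H](OC(C)=O)C[C@@]3(O)C(C)(C)CC[C@H](OC(C)=O)[C@]3(C)[C@H]2C[C@]12C(=O)OC=C2 | intermediate
33 | spiro enol lactone, C17 alcohol | OC[C@H]1[C@@H]2[C@@H](OC(C)=O)C[C@@]3(O)C(C)(C)CC[C@H](OC(C)=O)[C@]3(C)[C@H]2C[C@]12C(=O)OC=C2 | intermediate
34 | 15,16-epoxy lactone, C17 alcohol | OC[C@H]1[C@@H]2[C@@H](OC(C)=O)C[C@@]3(O)C(C)(C)CC[C@H](OC(C)=O)[C@]3(C)[C@H]2C[C@]12C(=O)O[C@@H]1O[C@@H]12 | intermediate
35 | 15,16-epoxy lactone, C17 acid | OC(=O)[C@H]1[C@@H]2[C@@H](OC(C)=O)C[C@@]3(O)C(C)(C)CC[C@H](OC(C)=O)[C@]3(C)[C@H]2C[C@]12C(=O)O[C@@H]1O[C@@H]12 | intermediate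
36 | spirocaesalmin | COC(=O)[C@H]1[C@@H]2[C@@H](OC(C)=O)C[C@@]3(O)C(C)(C)CC[C@H](OC(C)=O)[C@]3(C)[C@H]2C[C@]12C(=O)O[C@@H]1O[C@@H]12 | target

Total step count: 31 (ring A 9, ring C 11, union 2, key step 1, completion 8).
Longest linear sequence: 22 steps (steps 10–20, then 21–31).

Steps most likely to fail

Step 23. The C10 radical may be capped by hydrogen before it reaches C9, or it may close on the α-face of the cyclopentene and give the wrong ring fusion. The fallback makes the same radical without a hydride donor, by single-electron opening of the epoxide. It sets out from 7. Bu4NF should give the epoxy alcohol F1, and TEMPO/PhI(OAc)2 the β,γ-epoxy aldehyde F2, which is used cold and at once. The chromium/nickel coupling of step 21 with 24 should give the epoxy carbinol F3, and Dess–Martin oxidation the epoxy enone F4. Cp2TiCl (from Cp2TiCl2 and Mn dust, THF; trivalent titanium) should then open the epoxide at C10 to the tertiary radical, with the C5 oxygen held as a titanium alkoxide. The radical adds to C9 and the titanium enolate is protonated on work-up (titanocene-mediated epoxide-opening radical cyclisation). This returns to the route at 27.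

Step 29. The vanadium Lewis acid may open the acyloxy epoxide as it forms, or delivery from the C17 alkoxide may be too slow for the epoxide to accumulate. The fallback changes the directing group and the oxidant. It sets out from 33. TEMPO/PhI(OAc)2 in buffered aqueous MeCN should give the enol lactone acid F5. mCPBA with Na2HPO4 in CH2Cl2 at 0 °C, hydrogen-bonded to the C17 carboxyl, should then place the oxygen on the same face (carboxyl-directed peracid epoxidation). This returns to the route at 35, which is esterified at once in step 31.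

Step 7. The base may take a C6 proton instead of a methyl proton, which would put the double bond at C5=C6 and the hydroxyl on C10. The fallback replaces the base-induced elimination by a homolytic isomerisation. It sets out from 7. Cp2TiCl (Cp2TiCl2, Mn dust, THF) should open the epoxide to the β-titanoxy C10 radical, which loses a methyl hydrogen to a second titanium centre and gives the exocyclic alkene. No new compound is formed (F0), and the route is rejoined at 8.

Further compounds
F1 | step 23 | epoxy alcohol from 7 (C7–OH; 5α,10α-epoxide; 1α-OPMB) | C[C@@]12O[C@]1(CCO)C(C)(C)CC[C@@H]2OCc1ccc(OC)cc1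
F2 | step 23 | β,γ-epoxy aldehyde (C7 aldehyde) | C[C@@]12O[C@]1(CC=O)C(C)(C)CC[C@@H]2OCc1ccc(OC)cc1
F3 | step 23 | epoxy carbinol from F2 and 24 (C7 epimers) | C[C@@]12O[C@]1(CC(O)C3=CC[C@](CC(OC)OC)(C(=O)OC(C)(C)C)[C@H]3CO[Si](c4ccccc4)(c4ccccc4)C(C)(C)C)C(C)(C)CC[C@@H]2OCc1ccc(OC)cc1
F4 | step 23 | epoxy enone (C7 ketone; C8=C9) | C[C@@]12O[C@]1(CC(=O)C3=CC[C@](CC(OC)OC)(C(=O)OC(C)(C)C)[C@H]3CO[Si](c4ccccc4)(c4ccccc4)C(C)(C)C)C(C)(C)CC[C@@H]2OCc1ccc(OC)cc1
F5 | step 29 | spiro enol lactone, C17 acid | OC(=O)[C@H]1[C@@H]2[C@@H](OC(C)=O)C[C@@]3(O)C(C)(C)CC[C@H](OC(C)=O)[C@]3(C)[C@H]2C[C@]12C(=O)OC=C2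
F0 | step 7 | none | none
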